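Rings are lettered A to F from the phloroglucinol end, each numbered from its ether carbon nearer ring A. The route rests on disconnecting the bond between carbons 1 and 2 of ring A: this ring is built last by a Mg(OCH2Ph)2-mediated Claisen cyclisation in which the aryloxymethyl carbon of an enol-ether-masked 6-aryloxy-3,5-dioxohexanoate attacks its own ester carbon, closing and aromatising the ring in one operation. The step exploits the oxygen pattern of ring A, whose ether carbon 1 lies between the hydroxylated carbons 2 and 6 like a folded triketide. The precursor is perbenzylated pentamer B–F carrying a methyl (E)-3-benzyloxy-5-oxohex-2-enoate chain on the ring B carbon 1 oxygen.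

Key step: step 22

Remarks on the chemistry (assumptions):
- In rings C and E the second ether carbon is position 6 and the only CH is position 2. In rings B and D the second ether carbon is position 4 and the benzyloxy groups sit at positions 3 and 5.
- The target has no stereocentre. The only stereo-element on the way is the E enol ether of 28, 29 and 31.
- Compounds 1, 6, 25 and 27 are taken as purchased.
- The pentamer is grown from the ring F end by two alternating cycles. An ortho-formyl aryl bromide is coupled and its formyl group turned into the next phenol. A fluoride flanked by two formyl groups is displaced and those formyl groups become the two flanking benzyloxy groups.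

Step 1
Reactants: 1 3,4,5-trihydroxybenzaldehyde
Product: 2 3,4,5-tris(benzyloxy)benzaldehyde
Conditions: BnBr (3.3 equiv), K2CO3, DMF, 60 °C, N2
Reagents that add atoms: benzyl bromide, BrCc1ccccc1
Why: Williamson O-alkylation of the three phenoxides should be exhaustive and leaves the non-enolisable aldehyde untouched.

Step 2
Reactants: 2 3,4,5-tris(benzyloxy)benzaldehyde
Product: 3 2-bromo-3,4,5-tris(benzyloxy)benzaldehyde
Conditions: NBS (1.05 equiv), DMF, rt, dark
Reagents that add atoms: N-bromosuccinimide, O=C1CCC(=O)N1Br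
Why: Electrophilic aromatic bromination should go to position 2 (equivalent to position 6), which is ortho and para to benzyloxy groups, and stop at the monobromide because the product is more hindered and less electron-rich.

Step 3
Reactants: 2 3,4,5-tris(benzyloxy)benzaldehyde
Product: 5 3,4,5-tris(benzyloxy)phenol, via formate 4 (not isolated)
Conditions: mCPBA, CH2Cl2, 0 °C to rt; then K2CO3 (cat.), MeOH, rt
Reagents that add atoms: 3-chloroperoxybenzoic acid, OOC(=O)c1cccc(Cl)c1
Why: Baeyer–Villiger oxidation of an electron-rich benzaldehyde proceeds with aryl migration to the aryl formate, which carbonate-catalysed methanolysis cleaves to the phenol (Dakin-type sequence).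

Step 4
Reactants: 6 5-bromo-2-fluoro-1,3-dimethylbenzene
Product: 7 5-bromo-1,3-bis(dibromomethyl)-2-fluorobenzene
Conditions: NBS (4.4 equiv), AIBN (cat.), PhCF3, reflux
Reagents that add atoms: N-bromosuccinimide, O=C1CCC(=O)N1Br
Why: Radical benzylic (Wohl–Ziegler) bromination should take each methyl group to the dibromomethyl stage, where steric and polar effects retard a third substitution.

Step 5
Reactants: 7 5-bromo-1,3-bis(dibromomethyl)-2-fluorobenzene
Product: 8 5-bromo-2-fluorobenzene-1,3-dicarbaldehyde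
Conditions: AgNO3, acetone/H2O, reflux
Reagents that add atoms: water, O
Why: Silver-assisted hydrolysis of the two geminal dibromides (halide abstraction, capture by water, loss of HBr) unveils both aldehydes without touching the aryl halides.

Step 6
Reactants: 5 3,4,5-tris(benzyloxy)phenol; 3 2-bromo-3,4,5-tris(benzyloxy)benzaldehyde
Product: 9 3,4,5-tris(benzyloxy)-2-[3,4,5-tris(benzyloxy)phenoxy]benzaldehyde (dimer F–E aldehyde)
Conditions: CuI (20 mol%), picolinic acid (40 mol%), K3PO4, DMSO, 90 °C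
Reagents that add atoms: none
Why: Ullmann-type copper-catalysed C–O coupling of an unhindered, electron-rich phenol with an aryl bromide that is activated and chelated by its ortho formyl group, the arrangement that best tolerates the flanking benzyloxy group.

Step 7
Reactants: 9 dimer F–E aldehyde
Product: 11 3,4,5-tris(benzyloxy)-2-[3,4,5-tris(benzyloxy)phenoxy]phenol (dimer F–E phenol with a free hydroxyl at position 1 of ring E), via formate 10 (not isolated)
Conditions: mCPBA, CH2Cl2, 0 °C to rt; then K2CO3 (cat.), MeOH, rt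
Reagents that add atoms: 3-chloroperoxybenzoic acid, OOC(=O)c1cccc(Cl)c1
Why: Baeyer–Villiger oxidation with aryl migration is favoured because the formyl group is ortho to the aryloxy and para to a benzyloxy donor, and methanolysis of the formate frees the ring E phenol.

Step 8
Reactants: 11 dimer F–E phenol; 8 5-bromo-2-fluorobenzene-1,3-dicarbaldehyde
Product: 12 5-bromo-2-{3,4,5-tris(benzyloxy)-2-[3,4,5-tris(benzyloxy)phenoxy]phenoxy}benzene-1,3-dicarbaldehyde
Conditions: K2CO3, DMF, rt to 40 °C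
Reagents that add atoms: none
Why: Nucleophilic aromatic substitution through a Meisenheimer complex should be easy because the fluoride is flanked by two formyl groups, so the crowded ether bond at position 4 of ring D is made without a metal.

Step 9
Reactants: 12 dialdehyde of step 8
Product: 14 5-bromo-2-{3,4,5-tris(benzyloxy)-2-[3,4,5-tris(benzyloxy)phenoxy]phenoxy}benzene-1,3-diol, via diformate 13 (not isolated)
Conditions: mCPBA (3 equiv), CH2Cl2, 0 °C to rt; then K2CO3 (cat.), MeOH, rt, N2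
Reagents that add atoms: 3-chloroperoxybenzoic acid, OOC(=O)c1cccc(Cl)c1
Why: Twofold Baeyer–Villiger oxidation, each formyl group being ortho to the aryloxy donor, followed by formate methanolysis turns the two activating groups into the oxygens at positions 3 and 5 of ring D.

Step 10
Reactants: 14 bromoresorcinol of step 9
Product: 15 1,3-bis(benzyloxy)-5-bromo-2-{3,4,5-tris(benzyloxy)-2-[3,4,5-tris(benzyloxy)phenoxy]phenoxy}benzene (trimer F–E–D bromide)
Conditions: BnBr (2.5 equiv), K2CO3, DMF, 50 °C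
Reagents that add atoms: benzyl bromide, BrCc1ccccc1
Why: Williamson O-benzylation of the two phenols, each of which has only one ortho neighbour, should be complete under standard conditions.

Step 11
Reactants: 15 trimer F–E–D bromide
Product: 16 3,5-bis(benzyloxy)-4-{3,4,5-tris(benzyloxy)-2-[3,4,5-tris(benzyloxy)phenoxy]phenoxy}phenol (trimer F–E–D phenol with a free hydroxyl at position 1 of ring D)
Conditions: Pd2(dba)3 (2 mol%), t-BuXPhos (8 mol%), KOH, 1,4-dioxane/H2O, 100 °C; then aq. HCl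
Reagents that add atoms: potassium hydroxide, [K+].[OH-]
Why: Palladium-catalysed hydroxylation of an aryl bromide without ortho substituents (oxidative addition to zerovalent palladium, bromide–hydroxide exchange, C–O reductive elimination promoted by the bulky biarylphosphine) leaves benzyl and diaryl ethers intact.

Step 12
Reactants: 16 trimer F–E–D phenol; 3 2-bromo-3,4,5-tris(benzyloxy)benzaldehyde
Product: 17 tetramer F–E–D–C aldehyde: 3,4,5-tris(benzyloxy)-2-(aryloxy)benzaldehyde in which the aryloxy group is derived from phenol 16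
Conditions: CuI (20 mol%), picolinic acid (40 mol%), K3PO4, DMSO, 90 °C
Reagents that add atoms: none
Why: The same Ullmann-type copper-catalysed C–O coupling as in step 6, with the ring D phenol free of ortho substituents and the bromide assisted by its ortho formyl group.

Step 13
Reactants: 17 tetramer aldehyde
Product: 19 tetramer F–E–D–C phenol (17 with the formyl group replaced by a hydroxyl at position 1 of ring C), via formate 18 (not isolated)
Conditions: mCPBA, CH2Cl2, 0 °C to rt; then K2CO3 (cat.), MeOH, rt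
Reagents that add atoms: 3-chloroperoxybenzoic acid, OOC(=O)c1cccc(Cl)c1
Why: Baeyer–Villiger oxidation with aryl migration (formyl ortho to aryloxy and para to benzyloxy) and formate methanolysis, as in step 7.

Step 14
Reactants: 19 tetramer phenol; 8 5-bromo-2-fluorobenzene-1,3-dicarbaldehyde
Product: 20 5-bromo-2-(aryloxy)benzene-1,3-dicarbaldehyde in which the aryloxy group is derived from phenol 19
Conditions: K2CO3, DMF, rt to 40 °C
Reagents that add atoms: none
Why: Nucleophilic aromatic substitution of the doubly formyl-activated fluoride by the ring C phenoxide, as in step 8.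

Step 15
Reactants: 20 dialdehyde of step 14
Product: 22 5-bromo-2-(aryloxy)benzene-1,3-diol in which the aryloxy group is derived from phenol 19, via diformate 21 (not isolated)
Conditions: mCPBA (3 equiv), CH2Cl2, 0 °C to rt; then K2CO3 (cat.), MeOH, rt, N2
Reagents that add atoms: 3-chloroperoxybenzoic acid, OOC(=O)c1cccc(Cl)c1
Why: Twofold Baeyer–Villiger oxidation and formate methanolysis convert the two formyl groups into the oxygens at positions 3 and 5 of ring B, as in step 9.

Step 16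
Reactants: 22 bromoresorcinol of step 15
Product: 23 pentamer B–F bromide: 1,3-bis(benzyloxy)-5-bromo-2-(aryloxy)benzene in which the aryloxy group is derived from phenol 19
Conditions: BnBr (2.5 equiv), K2CO3, DMF, 50 °C
Reagents that add atoms: benzyl bromide, BrCc1ccccc1
Why: Williamson O-benzylation of both phenols completes the thirteen benzyl ethers of the pentamer.

Step 17
Reactants: 23 pentamer bromide
Product: 24 pentamer B–F phenol: 3,5-bis(benzyloxy)-4-(aryloxy)phenol in which the aryloxy group is derived from phenol 19 (free hydroxyl at position 1 of ring B)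
Conditions: Pd2(dba)3 (2 mol%), t-BuXPhos (8 mol%), KOH, 1,4-dioxane/H2O, 100 °C; then aq. HCl
Reagents that add atoms: potassium hydroxide, [K+].[OH-]
Why: Palladium-catalysed hydroxylation of the unhindered ring B bromide, the same reaction as in step 11.

Step 18
Reactants: 24 pentamer phenol; 25 2-chloro-N-methoxy-N-methylacetamide
Product: 26 N-methoxy-N-methyl-2-(aryloxy)acetamide in which the aryloxy group is derived from phenol 24
Conditions: K2CO3, DMF, 60 °C
Reagents that add atoms: none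
Why: Williamson alkylation (SN2) of the unhindered ring B phenoxide by the activated α-chloro amide installs the future carbons 1 and 6 of ring A with the acyl group already in Weinreb amide form.

Step 19
Reactants: 27 methyl acetoacetate
Product: 28 methyl (E)-3-methoxybut-2-enoate
Conditions: HC(OMe)3, H2SO4 (cat.), MeOH, rt; then distillation
Reagents that add atoms: trimethyl orthoformate, COC(OC)OC
Why: Acid-catalysed ketalisation by the orthoformate and loss of methanol on distillation give the conjugated enol ether as the thermodynamically preferred E isomer (ester and methoxy trans).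

Step 20
Reactants: 28 methyl (E)-3-methoxybut-2-enoate
Product: 29 methyl (E)-3-(benzyloxy)but-2-enoate
Conditions: BnOH (1.2 equiv), PPTS (cat.), toluene, 110 °C, MeOH distilled off
Reagents that add atoms: benzyl alcohol, OCc1ccccc1
Why: Acid-catalysed enol ether exchange (C-protonation to the oxocarbenium ion, addition of benzyl alcohol, loss of methanol) is driven by removal of methanol and ends again at the E isomer.

Step 21
Reactants: 29 methyl (E)-3-(benzyloxy)but-2-enoate; 26 Weinreb amide of step 18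
Product: 31 methyl (E)-3-(benzyloxy)-5-oxo-6-(aryloxy)hex-2-enoate in which the aryloxy group is derived from phenol 24, via lithium dienolate 30 (not isolated)
Conditions: LiN(iPr)2 (2.2 equiv) and 29 (2.2 equiv), THF, −78 °C; then 26, −78 °C; AcOH, −78 °C
Reagents that add atoms: none
Why: Kinetic γ-deprotonation gives the extended dienolate, which is acylated at its γ-carbon by the Weinreb amide (vinylogous Claisen condensation); the chelated tetrahedral adduct prevents over-addition and proton transfer from the more acidic product until the cold quench, and the E enol ether is retained.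

Step 22
Reactants: 31 keto enol ether ester of step 21
Product: 32 5-(benzyloxy)-2-(aryloxy)benzene-1,3-diol in which the aryloxy group is derived from phenol 24 (hexamer with free hydroxyls at positions 2 and 6 of ring A and fourteen benzyl ethers)
Conditions: Mg(OCH2Ph)2 (3 equiv, from Bu2Mg and PhCH2OH), toluene/PhCH2OH, 90 °C, argon; then aq. HCl, 0 °C
Reagents that add atoms: none
Why: Proposed new method: Mg(OCH2Ph)2 equilibrates the enolates of 31; the ketone enolate at the aryloxymethyl carbon (future carbon 1 of ring A) adds to the ester carbonyl (future carbon 2), the tetrahedral alkoxide expels its alkoxide, and the resulting 2-aryloxy-5-benzyloxycyclohex-4-ene-1,3-dione enolises twice to the resorcinol, which makes the C-acylation irreversible. The closest known reaction type is the alkoxide- or Mg(OMe)2-mediated Claisen (Dieckmann-type) cyclisation of 3,5,7-triketo esters and of ring-opened 2-pyrones to phloroglucinols, together with the enzymatic folding of a 3,5-dioxohexanoyl thioester; new here are a nucleophilic carbon activated by only one carbonyl plus an aryloxy group and a vinylogous carbonate as the acyl acceptor. Ring A closes in the 6-(enolendo)-exo-trig mode, since the enolate double bond lies inside the forming ring and the ester carbonyl oxygen outside it. No stereocentre is formed; the E enol ether only holds the ester and the ketone arm cis and ends up as the benzyl ether at position 4 of ring A. The selectivity needed is C- over O-acylation and reaction through the less acidic enolate: the more acidic C-4 methylene enolate has no productive cyclisation path, lactonisation through the ketone enol oxygen to the 2-pyrone is reversed by benzyloxide, and aromatisation drains both equilibria towards the carbocycle. Benzyloxide is used in place of methoxide so that transesterification and conjugate alkoxide exchange at the enol ether carbon are harmless and the oxygen at position 4 of ring A stays benzylated.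

Step 23
Reactants: 32 hexamer diol of step 22
Product: 33 target hexamer (CNP0114537.0)
Conditions: H2 (1 atm), Pd/C (10%), THF/MeOH, rt
Reagents that add atoms: none
Why: Heterogeneous catalytic hydrogenolysis cleaves all fourteen benzylic C–O bonds, while the diaryl ether bonds and the free phenols are inert under these conditions.

Compound list
1 | 3,4,5-trihydroxybenzaldehyde | O=Cc1cc(O)c(O)c(O)c1 | starting material
2 | 3,4,5-tris(benzyloxy)benzaldehyde | O=Cc1cc(OCc9ccccc9)c(OCc9ccccc9)c(OCc9ccccc9)c1 | intermediate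
3 | 2-bromo-3,4,5-tris(benzyloxy)benzaldehyde | O=Cc1cc(OCc9ccccc9)c(OCc9ccccc9)c(OCc9ccccc9)c1Br | intermediate
4 | 3,4,5-tris(benzyloxy)phenyl formate | O=COc1cc(OCc9ccccc9)c(OCc9ccccc9)c(OCc9ccccc9)c1 | intermediate (not isolated)
5 | 3,4,5-tris(benzyloxy)phenol | Oc1cc(OCc9ccccc9)c(OCc9ccccc9)c(OCc9ccccc9)c1 | intermediate
6 | 5-bromo-2-fluoro-1,3-dimethylbenzene | Cc1cc(Br)cc(C)c1F | starting material
7 | 5-bromo-1,3-bis(dibromomethyl)-2-fluorobenzene | BrC(Br)c1cc(Br)cc(C(Br)Br)c1F | intermediate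
8 | 5-bromo-2-fluorobenzene-1,3-dicarbaldehyde | O=Cc1cc(Br)cc(C=O)c1F | intermediate
9 | 3,4,5-tris(benzyloxy)-2-[3,4,5-tris(benzyloxy)phenoxy]benzaldehyde (dimer F–E aldehyde) | O=Cc4cc(OCc9ccccc9)c(OCc9ccccc9)c(OCc9ccccc9)c4Oc4cc(OCc9ccccc9)c(OCc9ccccc9)c(OCc9ccccc9)c4 | intermediate
10 | 3,4,5-tris(benzyloxy)-2-[3,4,5-tris(benzyloxy)phenoxy]phenyl formate | O=COc4cc(OCc9ccccc9)c(OCc9ccccc9)c(OCc9ccccc9)c4Oc4cc(OCc9ccccc9)c(OCc9ccccc9)c(OCc9ccccc9)c4 | intermediate (not isolated)
11 | 3,4,5-tris(benzyloxy)-2-[3,4,5-tris(benzyloxy)phenoxy]phenol (dimer F–E phenol) | Oc4cc(OCc9ccccc9)c(OCc9ccccc9)c(OCc9ccccc9)c4Oc4cc(OCc9ccccc9)c(OCc9ccccc9)c(OCc9ccccc9)c4 | intermediate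
12 | 5-bromo-2-{3,4,5-tris(benzyloxy)-2-[3,4,5-tris(benzyloxy)phenoxy]phenoxy}benzene-1,3-dicarbaldehyde | O=Cc1cc(Br)cc(C=O)c1Oc4cc(OCc9ccccc9)c(OCc9ccccc9)c(OCc9ccccc9)c4Oc4cc(OCc9ccccc9)c(OCc9ccccc9)c(OCc9ccccc9)c4 | intermediate
13 | 5-bromo-2-{3,4,5-tris(benzyloxy)-2-[3,4,5-tris(benzyloxy)phenoxy]phenoxy}-1,3-phenylene diformate | O=COc1cc(Br)cc(OC=O)c1Oc4cc(OCc9ccccc9)c(OCc9ccccc9)c(OCc9ccccc9)c4Oc4cc(OCc9ccccc9)c(OCc9ccccc9)c(OCc9ccccc9)c4 | intermediate (not isolated)
14 | 5-bromo-2-{3,4,5-tris(benzyloxy)-2-[3,4,5-tris(benzyloxy)phenoxy]phenoxy}benzene-1,3-diol | Oc1cc(Br)cc(O)c1Oc4cc(OCc9ccccc9)c(OCc9ccccc9)c(OCc9ccccc9)c4Oc4cc(OCc9ccccc9)c(OCc9ccccc9)c(OCc9ccccc9)c4 | intermediate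
15 | trimer F–E–D bromide: 1,3-bis(benzyloxy)-5-bromo-2-{3,4,5-tris(benzyloxy)-2-[3,4,5-tris(benzyloxy)phenoxy]phenoxy}benzene | Brc3cc(OCc9ccccc9)c(Oc4cc(OCc9ccccc9)c(OCc9ccccc9)c(OCc9ccccc9)c4Oc4cc(OCc9ccccc9)c(OCc9ccccc9)c(OCc9ccccc9)c4)c(OCc9ccccc9)c3 | intermediate
16 | trimer F–E–D phenol: 3,5-bis(benzyloxy)-4-{3,4,5-tris(benzyloxy)-2-[3,4,5-tris(benzyloxy)phenoxy]phenoxy}phenol | Oc3cc(OCc9ccccc9)c(Oc4cc(OCc9ccccc9)c(OCc9ccccc9)c(OCc9ccccc9)c4Oc4cc(OCc9ccccc9)c(OCc9ccccc9)c(OCc9ccccc9)c4)c(OCc9ccccc9)c3 | intermediate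
17 | tetramer F–E–D–C aldehyde: 3,4,5-tris(benzyloxy)-2-(aryloxy)benzaldehyde, aryloxy from phenol 16 | O=Cc3cc(OCc9ccccc9)c(OCc9ccccc9)c(OCc9ccccc9)c3Oc3cc(OCc9ccccc9)c(Oc4cc(OCc9ccccc9)c(OCc9ccccc9)c(OCc9ccccc9)c4Oc4cc(OCc9ccccc9)c(OCc9ccccc9)c(OCc9ccccc9)c4)c(OCc9ccccc9)c3 | intermediate
18 | tetramer formate: 3,4,5-tris(benzyloxy)-2-(aryloxy)phenyl formate, aryloxy from phenol 16 | O=COc3cc(OCc9ccccc9)c(OCc9ccccc9)c(OCc9ccccc9)c3Oc3cc(OCc9ccccc9)c(Oc4cc(OCc9ccccc9)c(OCc9ccccc9)c(OCc9ccccc9)c4Oc4cc(OCc9ccccc9)c(OCc9ccccc9)c(OCc9ccccc9)c4)c(OCc9ccccc9)c3 | intermediate (not isolated)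
19 | tetramer F–E–D–C phenol: 3,4,5-tris(benzyloxy)-2-(aryloxy)phenol, aryloxy from phenol 16 | Oc3cc(OCc9ccccc9)c(OCc9ccccc9)c(OCc9ccccc9)c3Oc3cc(OCc9ccccc9)c(Oc4cc(OCc9ccccc9)c(OCc9ccccc9)c(OCc9ccccc9)c4Oc4cc(OCc9ccccc9)c(OCc9ccccc9)c(OCc9ccccc9)c4)c(OCc9ccccc9)c3 | intermediate
20 | 5-bromo-2-(aryloxy)benzene-1,3-dicarbaldehyde, aryloxy from phenol 19 | O=Cc1cc(Br)cc(C=O)c1Oc3cc(OCc9ccccc9)c(OCc9ccccc9)c(OCc9ccccc9)c3Oc3cc(OCc9ccccc9)c(Oc4cc(OCc9ccccc9)c(OCc9ccccc9)c(OCc9ccccc9)c4Oc4cc(OCc9ccccc9)c(OCc9ccccc9)c(OCc9ccccc9)c4)c(OCc9ccccc9)c3 | intermediate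
21 | 5-bromo-2-(aryloxy)-1,3-phenylene diformate, aryloxy from phenol 19 | O=COc1cc(Br)cc(OC=O)c1Oc3cc(OCc9ccccc9)c(OCc9ccccc9)c(OCc9ccccc9)c3Oc3cc(OCc9ccccc9)c(Oc4cc(OCc9ccccc9)c(OCc9ccccc9)c(OCc9ccccc9)c4Oc4cc(OCc9ccccc9)c(OCc9ccccc9)c(OCc9ccccc9)c4)c(OCc9ccccc9)c3 | intermediate (not isolated)
22 | 5-bromo-2-(aryloxy)benzene-1,3-diol, aryloxy from phenol 19 | Oc1cc(Br)cc(O)c1Oc3cc(OCc9ccccc9)c(OCc9ccccc9)c(OCc9ccccc9)c3Oc3cc(OCc9ccccc9)c(Oc4cc(OCc9ccccc9)c(OCc9ccccc9)c(OCc9ccccc9)c4Oc4cc(OCc9ccccc9)c(OCc9ccccc9)c(OCc9ccccc9)c4)c(OCc9ccccc9)c3 | intermediate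
23 | pentamer B–F bromide: 1,3-bis(benzyloxy)-5-bromo-2-(aryloxy)benzene, aryloxy from phenol 19 | Brc2cc(OCc9ccccc9)c(Oc3cc(OCc9ccccc9)c(OCc9ccccc9)c(OCc9ccccc9)c3Oc3cc(OCc9ccccc9)c(Oc4cc(OCc9ccccc9)c(OCc9ccccc9)c(OCc9ccccc9)c4Oc4cc(OCc9ccccc9)c(OCc9ccccc9)c(OCc9ccccc9)c4)c(OCc9ccccc9)c3)c(OCc9ccccc9)c2 | intermediate
24 | pentamer B–F phenol: 3,5-bis(benzyloxy)-4-(aryloxy)phenol, aryloxy from phenol 19 (thirteen benzyl ethers, free hydroxyl at position 1 of ring B) | Oc2cc(OCc9ccccc9)c(Oc3cc(OCc9ccccc9)c(OCc9ccccc9)c(OCc9ccccc9)c3Oc3cc(OCc9ccccc9)c(Oc4cc(OCc9ccccc9)c(OCc9ccccc9)c(OCc9ccccc9)c4Oc4cc(OCc9ccccc9)c(OCc9ccccc9)c(OCc9ccccc9)c4)c(OCc9ccccc9)c3)c(OCc9ccccc9)c2 | intermediate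
25 | 2-chloro-N-methoxy-N-methylacetamide | CON(C)C(=O)CCl | starting material
26 | N-methoxy-N-methyl-2-(aryloxy)acetamide, aryloxy from phenol 24 | CON(C)C(=O)COc2cc(OCc9ccccc9)c(Oc3cc(OCc9ccccc9)c(OCc9ccccc9)c(OCc9ccccc9)c3Oc3cc(OCc9ccccc9)c(Oc4cc(OCc9ccccc9)c(OCc9ccccc9)c(OCc9ccccc9)c4Oc4cc(OCc9ccccc9)c(OCc9ccccc9)c(OCc9ccccc9)c4)c(OCc9ccccc9)c3)c(OCc9ccccc9)c2 | intermediate
27 | methyl acetoacetate | COC(=O)CC(C)=O | starting material
28 | methyl (E)-3-methoxybut-2-enoate | COC(=O)/C=C(/OC)C | intermediate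
29 | methyl (E)-3-(benzyloxy)but-2-enoate | COC(=O)/C=C(/OCc9ccccc9)C | intermediate
30 | lithium dienolate of 29 (lithium 3-(benzyloxy)-1-methoxybuta-1,3-dien-1-olate) | C=C(OCc9ccccc9)/C=C(\[O-])OC.[Li+] | intermediate (not isolated)
31 | methyl (E)-3-(benzyloxy)-5-oxo-6-(aryloxy)hex-2-enoate, aryloxy from phenol 24 (key-step precursor) | COC(=O)/C=C(/OCc9ccccc9)CC(=O)COc2cc(OCc9ccccc9)c(Oc3cc(OCc9ccccc9)c(OCc9ccccc9)c(OCc9ccccc9)c3Oc3cc(OCc9ccccc9)c(Oc4cc(OCc9ccccc9)c(OCc9ccccc9)c(OCc9ccccc9)c4Oc4cc(OCc9ccccc9)c(OCc9ccccc9)c(OCc9ccccc9)c4)c(OCc9ccccc9)c3)c(OCc9ccccc9)c2 | intermediate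
32 | 5-(benzyloxy)-2-(aryloxy)benzene-1,3-diol, aryloxy from phenol 24 (hexamer with free hydroxyls at positions 2 and 6 of ring A and fourteen benzyl ethers) | Oc1cc(OCc9ccccc9)cc(O)c1Oc2cc(OCc9ccccc9)c(Oc3cc(OCc9ccccc9)c(OCc9ccccc9)c(OCc9ccccc9)c3Oc3cc(OCc9ccccc9)c(Oc4cc(OCc9ccccc9)c(OCc9ccccc9)c(OCc9ccccc9)c4Oc4cc(OCc9ccccc9)c(OCc9ccccc9)c(OCc9ccccc9)c4)c(OCc9ccccc9)c3)c(OCc9ccccc9)c2 | intermediate
33 | target hexamer CNP0114537.0 (all hydroxyls free) | Oc1cc(O)c(Oc2cc(O)c(Oc3cc(O)c(O)c(O)c3Oc3cc(O)c(Oc4cc(O)c(O)c(O)c4Oc4cc(O)c(O)c(O)c4)c(O)c3)c(O)c2)c(O)c1 | target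

Total step count: 23. Longest linear sequence: 18 steps (steps 1, 3, 6 to 18, 21, 22 and 23).

Steps most likely to fail

1. Step 22 (the proposed new method). The substrate may rest as the unreactive enolate of the doubly activated C-4 methylene, or be drained by lactonisation to a 2-pyrone that does not reopen fast enough, so that the carbocycle never closes. The fallback uses only reactions already in the route; it sets out from phenol 24 and comes back at the target 33. Phenol 24 is put through one more turn of the fluoride-displacement and Baeyer–Villiger cycle. Substitution on dialdehyde 8 (K2CO3, DMF) should give the hexamer dialdehyde F1. mCPBA and then K2CO3/MeOH should give, by way of the hexamer diformate F2, the hexamer bromoresorcinol F3. Benzylation (BnBr, K2CO3, DMF) gives the hexamer bromide F4. Palladium-catalysed hydroxylation as in step 17 gives the hexamer phenol F5, which has fifteen benzyl ethers and a free hydroxyl para to the ether oxygen of ring A. Hydrogenolysis under the conditions of step 23 then gives 33.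

2. Step 12 (step 6 forms the same kind of bond). Oxidative addition and ligand exchange at a bromide flanked by formyl and benzyloxy groups may be slow on the large phenol partner, and protodebromination of 3 may then win. The fallback reverses the roles of the two rings; it sets out from bromide 15 and comes back at aldehyde 17, so step 11 is not needed. Purchased 2,3,4-trihydroxybenzaldehyde is benzylated to 2,3,4-tris(benzyloxy)benzaldehyde F6. This is oxidised (mCPBA, then K2CO3/MeOH) through 2,3,4-tris(benzyloxy)phenyl formate F7 to 2,3,4-tris(benzyloxy)phenol F8. Magnesium-mediated formylation at its only free ortho position (MgCl2, Et3N, paraformaldehyde, MeCN, reflux) gives 2-hydroxy-3,4,5-tris(benzyloxy)benzaldehyde F9. Copper-catalysed coupling of this phenol with the unhindered bromide 15 (CuI, picolinic acid, K3PO4, DMSO) then places the steric load on the phenol, which such couplings tolerate better, and gives 17.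

3. Step 21. Proton transfer from the acidic aryloxymethylene group of the Weinreb amide to the dienolate may outrun addition, attack may occur through the α-carbon, and the product may lactonise on work-up. The fallback replaces the acylation by an aldol addition and oxidation; it sets out from 26 and comes back at 31. Reduction of 26 (LiAlH4, THF, −78 °C) gives the pentamer aryloxyacetaldehyde F10. Vinylogous aldol addition of dienolate 30 at −78 °C with a cold acetic acid quench gives the racemic pentamer hydroxy ester F11. Dess–Martin periodinane oxidises its secondary alcohol to the ketone 31.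

Further compounds
F1 | step 22 | hexamer dialdehyde: 5-bromo-2-(aryloxy)benzene-1,3-dicarbaldehyde, aryloxy from phenol 24 | O=Cc1cc(Br)cc(C=O)c1Oc2cc(OCc9ccccc9)c(Oc3cc(OCc9ccccc9)c(OCc9ccccc9)c(OCc9ccccc9)c3Oc3cc(OCc9ccccc9)c(Oc4cc(OCc9ccccc9)c(OCc9ccccc9)c(OCc9ccccc9)c4Oc4cc(OCc9ccccc9)c(OCc9ccccc9)c(OCc9ccccc9)c4)c(OCc9ccccc9)c3)c(OCc9ccccc9)c2
F2 | step 22 | hexamer diformate: 5-bromo-2-(aryloxy)-1,3-phenylene diformate, aryloxy from phenol 24 | O=COc1cc(Br)cc(OC=O)c1Oc2cc(OCc9ccccc9)c(Oc3cc(OCc9ccccc9)c(OCc9ccccc9)c(OCc9ccccc9)c3Oc3cc(OCc9ccccc9)c(Oc4cc(OCc9ccccc9)c(OCc9ccccc9)c(OCc9ccccc9)c4Oc4cc(OCc9ccccc9)c(OCc9ccccc9)c(OCc9ccccc9)c4)c(OCc9ccccc9)c3)c(OCc9ccccc9)c2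
F3 | step 22 | hexamer bromoresorcinol: 5-bromo-2-(aryloxy)benzene-1,3-diol, aryloxy from phenol 24 | Oc1cc(Br)cc(O)c1Oc2cc(OCc9ccccc9)c(Oc3cc(OCc9ccccc9)c(OCc9ccccc9)c(OCc9ccccc9)c3Oc3cc(OCc9ccccc9)c(Oc4cc(OCc9ccccc9)c(OCc9ccccc9)c(OCc9ccccc9)c4Oc4cc(OCc9ccccc9)c(OCc9ccccc9)c(OCc9ccccc9)c4)c(OCc9ccccc9)c3)c(OCc9ccccc9)c2
F4 | step 22 | hexamer bromide: 1,3-bis(benzyloxy)-5-bromo-2-(aryloxy)benzene, aryloxy from phenol 24 | Brc1cc(OCc9ccccc9)c(Oc2cc(OCc9ccccc9)c(Oc3cc(OCc9ccccc9)c(OCc9ccccc9)c(OCc9ccccc9)c3Oc3cc(OCc9ccccc9)c(Oc4cc(OCc9ccccc9)c(OCc9ccccc9)c(OCc9ccccc9)c4Oc4cc(OCc9ccccc9)c(OCc9ccccc9)c(OCc9ccccc9)c4)c(OCc9ccccc9)c3)c(OCc9ccccc9)c2)c(OCc9ccccc9)c1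
F5 | step 22 | hexamer phenol: 3,5-bis(benzyloxy)-4-(aryloxy)phenol, aryloxy from phenol 24 (free hydroxyl at position 4 of ring A, fifteen benzyl ethers) | Oc1cc(OCc9ccccc9)c(Oc2cc(OCc9ccccc9)c(Oc3cc(OCc9ccccc9)c(OCc9ccccc9)c(OCc9ccccc9)c3Oc3cc(OCc9ccccc9)c(Oc4cc(OCc9ccccc9)c(OCc9ccccc9)c(OCc9ccccc9)c4Oc4cc(OCc9ccccc9)c(OCc9ccccc9)c(OCc9ccccc9)c4)c(OCc9ccccc9)c3)c(OCc9ccccc9)c2)c(OCc9ccccc9)c1
F6 | step 12 | 2,3,4-tris(benzyloxy)benzaldehyde | O=Cc1ccc(OCc9ccccc9)c(OCc9ccccc9)c1OCc9ccccc9
F7 | step 12 | 2,3,4-tris(benzyloxy)phenyl formate | O=COc1ccc(OCc9ccccc9)c(OCc9ccccc9)c1OCc9ccccc9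
F8 | step 12 | 2,3,4-tris(benzyloxy)phenol | Oc1ccc(OCc9ccccc9)c(OCc9ccccc9)c1OCc9ccccc9
F9 | step 12 | 2-hydroxy-3,4,5-tris(benzyloxy)benzaldehyde | O=Cc1cc(OCc9ccccc9)c(OCc9ccccc9)c(OCc9ccccc9)c1O
F10 | step 21 | pentamer aryloxyacetaldehyde: 2-(aryloxy)acetaldehyde, aryloxy from phenol 24 | O=CCOc2cc(OCc9ccccc9)c(Oc3cc(OCc9ccccc9)c(OCc9ccccc9)c(OCc9ccccc9)c3Oc3cc(OCc9ccccc9)c(Oc4cc(OCc9ccccc9)c(OCc9ccccc9)c(OCc9ccccc9)c4Oc4cc(OCc9ccccc9)c(OCc9ccccc9)c(OCc9ccccc9)c4)c(OCc9ccccc9)c3)c(OCc9ccccc9)c2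
F11 | step 21 | pentamer hydroxy ester: methyl (E)-3-(benzyloxy)-5-hydroxy-6-(aryloxy)hex-2-enoate, racemic at C-5, aryloxy from phenol 24 | COC(=O)/C=C(/OCc9ccccc9)CC(O)COc2cc(OCc9ccccc9)c(Oc3cc(OCc9ccccc9)c(OCc9ccccc9)c(OCc9ccccc9)c3Oc3cc(OCc9ccccc9)c(Oc4cc(OCc9ccccc9)c(OCc9ccccc9)c(OCc9ccccc9)c4Oc4cc(OCc9ccccc9)c(OCc9ccccc9)c(OCc9ccccc9)c4)c(OCc9ccccc9)c3)c(OCc9ccccc9)c2
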